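If a flask makes no target until its radical scavenger is used up, and the initiator consumes that scavenger at a rate proportional to c(initiator), then the wait before target appears, the induction period, goes as c(radical scavenger)/c(initiator). The flasks to be ranked differ in initiator.

the same everywhere: substrate 0.0010 M; radical scavenger 6.7 µM
- Wednesday's: partner 0.70 mM; initiator 26 µM; run made earlier
- Friday's: partner 0.70 mM; initiator 59 µM; run made earlier
- Monday's: partner 0.70 mM; initiator 83 µM; run made earlier
- maple: partner 0.700 mM; initiator 80 µM; time 3.0 min
- ash: partner 0.700 mM; initiator 100 µM; time 3.0 min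
- cedar: partner 0.700 mM; initiator 30 µM; time 3.0 min
- oak: partner 0.700 mM; initiator 50 µM; time 3.0 min

| Wednesday's: time / min | Wednesday's: target / % | Friday's: time / min | Friday's: target / % | Monday's: time / min | Monday's: target / % |
|---|---|---|---|---|---|
| 0.833 | 0 | 0.833 | 0 | 0.833 | 0.1 |
| 1.50 | 1.5 | 1.50 | 2.5 | 1.50 | 25.9 |
| 2.50 | 1.2 | 2.50 | 36.4 | 2.50 | 50.8 |
| 3.00 | 2.0 | 3.00 | 48.7 | 3.00 | 54.8 |

(standard deviation of a reading: 1 percentage point)

* the flasks put in order of amount of target, in percent of the substrate charged, best first, at 3.0 min (maple / ash / cedar / oak)
* the amount of target, in percent of the substrate charged of the flask you put first, at 3.0 min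
* the amount of target, in percent of the substrate charged of the flask you put last, at 3.0 min

A straight line through the readings of Friday's run at 1.50 min and 2.50 min meets zero at 1.43 min. We call this onset times c(initiator)/c(radical scavenger) the scavenger clock, 12.6 min. It puts the onset of Monday's run at 1.01 min, between its readings at 0.833 min and 1.50 min. For Wednesday's run it gives 3.24 min, later than the last reading, and that run shows 2.0%.

Oak looks nearly like Friday's run, with 50 µM of initiator against 59 µM. The clock gives oak an onset of 1.68 min, later than Friday's by 0.257 min. So we expect oak at 3.0 min to stand where Friday's run stood at 2.74 min, which between its readings is 42.4%. Cedar's onset is 2.80 min, which leaves it 0.200 min, so we put cedar last.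

The forecast reads the runs the same way: “Product appears only after the scavenger is gone.” It gives ash > maple > oak > cedar, with 58% for ash and 5% for cedar. For oak it says 39% where we said 42.4%.

The flasks give ash > maple > oak > cedar: 59.1% in ash, 40.0% in oak and 1.22% in cedar.

    substrate + initiating radical → capped initiator + first chain carrier (k = 1.31 × 10⁷ M⁻¹ s⁻¹)
    2 first chain carrier → ended chains A (k = 7.50 × 10⁶ M⁻¹ s⁻¹)
    partner + target → over-reaction product (k = 1.74 M⁻¹ s⁻¹)
    partner + first chain carrier → target + second chain carrier (k = 1.89 × 10⁵ M⁻¹ s⁻¹)
    initiator → 2 initiating radical (k = 6.62 × 10⁻⁴ s⁻¹)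
    second chain carrier + radical scavenger → ended chains C (k = 1.27 × 10⁹ M⁻¹ s⁻¹)
    substrate + second chain carrier → by-product + first chain carrier (k = 7.56 × 10⁵ M⁻¹ s⁻¹)
    2 second chain carrier → ended chains B (k = 2.90 × 10⁶ M⁻¹ s⁻¹)

In ash the half-life of target by the step to over-reaction product, 17 min at 1.41 min, is longer than the 3.0 min of the run. At 3.00 min ash holds 1.88% of over-reaction product beside 59.1% of target. The clock gives ash an onset of 0.841 min. A neighbour of ash, charged with 1.1 × 10⁻⁵ M of radical scavenger and otherwise the same, gets 1.38 min, later than ash, and at 3.0 min it holds 53.6% of target.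

(Readings and results were generated by integration with made-up constants; noise was put on by code.)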